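Remark on the chemistry: flavanone locants are used for all intermediates (unit A unprimed with a primed aryl ring, unit B double-primed with a triple-primed aryl ring). Two design choices apply throughout: the fluoroarene carries its two benzyloxy groups before it is attached, because fluorine left on C-5/C-7 could not be exchanged for oxygen later without opening the flavanones; and no bis-γ-lactone (O-1 to C-4'', O-1'' to C-4) is used, because with the meso-type C-3/C-3'' relation it would have to be a trans-fused 3,7-dioxabicyclo[3.3.0]octane-4,8-dione.

## Structural features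

The target is a 3,3''-biflavanone: two 5,7-dihydroxy-2-arylchroman-4-one units joined by the single bond C-3–C-3''. Each unit is a phloroglucinol-type benzene ring fused to a dihydropyranone (O-1, C-2, C-3, C-4, C-4a, C-8a), with a 4-methoxyphenyl ring on C-2 of unit A and a 4-hydroxyphenyl ring on C-2'' of unit B. The four stereocentres C-2, C-3, C-3'' and C-2'' are contiguous on a four-carbon chain. Both pyranone rings are 2,3-trans (2S,3R and 2''R,3''S), and the two halves are mirror images apart from the 4'-O-methyl group, so the molecule is chiral only through that remote methyl (pseudo-meso). Fragile sites are the hydrogens on C-3 and C-3'' (α to a ketone, epimerisable), the benzylic aryl ether bonds C-2–O-1 and C-2''–O-1'' (β to the ketones; lost by E1cB opening in base and by ionisation in acid) and the electron-rich phloroglucinol phenols. The real difficulty is the hindered C-3–C-3'' bond together with the relative configuration of four adjacent centres, and then telling apart two halves that differ only at a para oxygen. The chain C-2–C-3–C-3''–C-2'' maps onto four adjacent sp3 carbons of an all-cis 3,6-diarylcyclohex-4-ene-1,2-dicarboxylic anhydride: the two alkene carbons stand where O-1 and O-1'' will be, and the anhydride carbonyl carbons are C-4 and C-4''. The key step exploits this, because that cyclohexene is the endo adduct of an E,E-1,4-diarylbutadiene and a cis dienophile.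

## Logic of the disconnections

20 from 19. The five O–CH2Ph bonds (on O-5, O-7, O-5'', O-7'' and O-4''') are cut. Every phenol other than the 4'-methyl ether is thereby carried as one kind of ether that leaves in a single neutral step, so no free phloroglucinol ring has to survive oxidants or bases. The forward step must spare the benzylic C-2–O-1 bonds, the ketones and the methyl ether.

19 from 17 (through 18). The aryl ether bonds O-1–C-8a and O-1''–C-8a'' are cut, with fluorine placed on C-8a and C-8a''. The cut lies on the aryl side of oxygen so that the C-2–O bonds are never broken in the forward direction and configuration at C-2 and C-2'' is retained. Both pyranone rings disappear and an open-chain 1,4-diketone with two O-formyl groups remains. The forward closure has to outrun retro-aldol cleavage of the β-hydroxy ketones in 18.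

17 from 15 (through 16). The oxygens on C-2 and C-2'' are replaced by carbon and the two new carbons are joined as a cis double bond. The four contiguous centres thereby become ring atoms of a cyclohexene whose relative configuration can be set in one step, so an acyclic stereochemical problem becomes a cyclic one. The forward steps demand attack of ozone on the alkene in the presence of electron-rich arenes, and migration of the benzylic carbon with retention before the α-aryl aldehyde groups of 16 can enolise.

15 from 9 and 12 (through 13 and 14). The bonds C-4–C-4a and C-4''–C-4a'' are cut between carbonyl carbon and arene, so that one molecule of 9 is joined to two molecules of 12. Both phloroglucinol rings arrive ready-made, with protected oxygens and the fluorine leaving group in place, and 9 keeps only the four stereocentres and two formyl groups. The forward addition must occur at one defined arene carbon, which the bromine of 12 ensures, must take place at both formyl groups, and must not epimerise the centres α to the carbonyl groups.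

12 from 11, and 11 from 10. The C–Br bond and then two C–O bonds are cut, which leads to a symmetrical commercial arene. The forward steps must stop after two of the three fluorines are replaced, and bromination must take the position next to fluorine.

9 from 8, 8 from 7, and 7 from 6. No skeletal bond is cut: the formyl carbons of 9 are traced through the hydroxymethyl groups of 8 to the anhydride carbons of 6, and single-enantiomer 8 is traced to racemic 7. The separation is placed at the first robust, hydrogen-bonding intermediate and before any costly fragment is attached. The oxidation-state changes must not epimerise centres α to carbonyl. The separation must distinguish enantiomers whose only difference is methyl versus benzyl on otherwise mirror-related rings.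

6 from 4 and 5. The ring bonds that become C-2–C-3 and C-2''–C-3'' are cut, which opens the cyclohexene into a diene and a cis dienophile. This gives the greatest simplification: four stereocentres and the C-3/C-3'' backbone come from two flat achiral components. The forward step must be suprafacial and endo. Its absolute sense cannot be controlled, because the diene termini differ only at remote para oxygens; benzyl is kept on the second oxygen because it differs enough from methyl for the later separation and leaves with the other benzyl groups.

4 from 2 and 3, and 2 from 1. The central C=C bond of 4 is cut into a phosphonate carbanion and an enal, then the C–P bond is cut. An E-selective phosphonate olefination gives the E,E geometry directly, so no separate isomerisation step is needed and two commercial components remain. The forward olefination must form the new double bond E and leave the existing one untouched.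

## Other disconnections considered

Alternative 1: In each half the ring bonds C-4a–C-5 and C-8–C-8a are cut, so both phloroglucinol rings are removed and the four stereocentres stay on the bis(5-bromo-2,3-dihydro-4H-pyran-4-one) A2.
- Forward key step: two equivalents of 1-methoxy-1,3-bis(trimethylsilyloxy)buta-1,3-diene A3 would add across the C-4a=C-8a bonds of A2, the CH2 terminus bonding to the oxygen-bearing C-8a and the ketene-acetal carbon to the brominated C-4a. Loss of hydrogen halide, alcohol and silanol after each addition would aromatise both rings to the 4'''-O-benzyl ether A1, one hydrogenolysis from 20.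
- In favour: the 5,7-oxygenation arrives with the correct pattern and no aryl–metal or aryl fluoride chemistry is needed.
- Against, here: the key step creates no stereocentre. All four centres and the C-3–C-3'' bond must already be present in A2, whose dihydropyranone rings are as prone to C-3 epimerisation and E1cB opening as the flavanones. A2 is a β-alkoxy enone, a weak dienophile that would have to react twice beside the substituted C-3 carbons, and the aromatisation needs acid or base while C-2 and C-3 are labile.
- Comparison: structurally it postpones the hard problem, which the chosen plan solves in step 3. Mechanistically a double cycloaddition–aromatisation on a donor-substituted bromo-enone is less certain than the addition of 4 to 5. On step economy after the key step it is the better (one step to 20 against ten further steps), and it is also the better in protecting-group economy and in avoiding the ring closure of step 12. These gains do not outweigh an undefined route to A2 that would need its own way of setting four centres and the absolute configuration.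

Alternative 2: The C-2–C-3 bond of unit A is cut. C-3 becomes a diazo carbon and C-2 the benzylic CH2 of a 4-methoxybenzyl ether on O-1, which gives the diazoketone A5 with unit B already a complete flavanone.
- Forward key step: Rh2(PTTL)4, dirhodium tetrakis[N-phthaloyl-tert-leucinate] (divalent rhodium; enantiomer chosen to deliver the S configuration at C-2), would take N2 from A5, and the rhodium-bound carbene carbon C-3 would insert into a benzylic C–H bond of the 4-methoxybenzyl ether. This closes the pyranone of unit A and gives the fully protected biflavanone A4.
- In favour: it is highly convergent, the C–H bond is activated by oxygen and by the anisyl ring, and the key step ends at the complete skeleton. The catalyst rather than a separation would decide the configuration at C-2, and on this point it is better than the chosen plan, which discards half of 7.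
- Against, here: the carbene carbon bears C-3'' with its hydrogen, so 1,2-hydride migration is the expected fast competitor. Other benzylic ether C–H bonds and electron-rich arenes are within reach. The cis or trans outcome at C-2/C-3 and its match with the existing centres are open. A5 needs unit B as a single enantiomer and a diazo transfer onto a hindered, non-activated ketone.
- Comparison: both plans end with deprotection, so they are equal there. The alternative is better in absolute stereocontrol and convergence in principle. It is worse in the number of competing carbene pathways, needs three kinds of oxygen protection against one, and does not use the pseudo-symmetry, so each half must be built separately and the total count would be higher.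

Alternative 3: C-3, C-3'', C-4 and C-4'' are hidden in a furan (C-4 and C-4'' as its α-carbons), and in unit B the bonds O-1''–C-2'' and C-2''–C-3'' are cut. This gives the furyl phenol A7 and 4-(benzyloxy)benzaldehyde A8.
- Forward key step: under a chiral phosphoric acid, A7 and A8 would form an oxocarbenium ion on the phenol oxygen, which the furan β-carbon attacks (oxa-Pictet–Spengler reaction). This closes the second pyran and gives the pentacyclic furan A6. Oxidative opening of the furan to the Z-ene-dione A9, reduction of its C-3=C-3'' bond and debenzylation would follow.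
- In favour: the furan protects the epimerisable 1,4-diketone through the synthesis. The configuration at C-2'' would be catalyst-controlled without a separation, a point on which it is better than the chosen plan.
- Against, here: the key step sets only C-2''. C-3 and C-3'' arise later in the reduction of the tetrasubstituted ene-dione A9, where syn addition gives the meso-type relation but the relation to C-2 and C-2'' rests on thermodynamics. The furan must react at its less nucleophilic β-position. The C-2–O bonds of A6 are doubly benzylic and could ionise under the acid catalyst. The furan must be opened oxidatively beside five electron-rich arenes.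
- Comparison: the two plans are equal in leaning on the 2,3-trans preference of the chromanones, although the chosen plan also delivers that arrangement kinetically. The chosen plan sets four centres in one precedented step, the alternative one centre per key step. After the key step the alternative is shorter (about three steps against ten), but with the preparation of A7 counted the total is unlikely to be lower.

Key step: step 3

## Route

Step 1
Reactants: 1 4-(benzyloxy)benzyl chloride
Product: 2 diethyl [4-(benzyloxy)benzyl]phosphonate
Conditions: P(OEt)3 (neat), 150 °C
Reagents that add atoms: triethyl phosphite, CCOP(OCC)OCC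
Why: Michaelis–Arbuzov reaction: the phosphite displaces the benzylic chloride and chloride dealkylates the phosphonium ion; benzylic halides are standard substrates and chloroethane distils off.

Step 2
Reactants: 2 diethyl [4-(benzyloxy)benzyl]phosphonate; 3 (E)-4-methoxycinnamaldehyde
Product: 4 (1E,3E)-1-[4-(benzyloxy)phenyl]-4-(4-methoxyphenyl)buta-1,3-diene
Conditions: KOt-Bu, THF, 0 °C → rt
Reagents that add atoms: none
Why: Horner–Wadsworth–Emmons olefination: the benzylphosphonate carbanion adds reversibly to the non-enolisable enal and eliminates phosphate through the anti pathway, so the new double bond forms E and the existing E-alkene is untouched; no isomerisation step is needed.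

Step 3
Reactants: 4 (1E,3E)-1-[4-(benzyloxy)phenyl]-4-(4-methoxyphenyl)buta-1,3-diene; 5 maleic anhydride
Product: 6 racemic all-cis 4-[4-(benzyloxy)phenyl]-7-(4-methoxyphenyl)-3a,4,7,7a-tetrahydro-2-benzofuran-1,3-dione
Conditions: xylenes, 140 °C, N2
Reagents that add atoms: none
Why: A thermal, concerted, suprafacial Diels–Alder cycloaddition of normal electron demand: the HOMO of the electron-rich s-cis diene 4 overlaps with the LUMO of 5, and both σ-bonds (the later C-2–C-3 and C-2''–C-3'') form in one step. The closest known reaction is the addition of (E,E)-1,4-diarylbuta-1,3-dienes to maleic anhydride, which gives all-cis adducts. The only ring closed is the cyclohexene, by intermolecular [4+2] cycloaddition; the anhydride ring is brought in intact. The two aryl-bearing centres are set relative to each other by the E,E geometry of 4, because suprafacial bonding at both termini turns both outward aryl groups to the same face. The two anhydride-bearing centres are cis to each other because the dienophile is a ring-locked cis alkene that adds suprafacially. Their relation to the aryl centres comes from the endo transition state, in which the carbonyl groups lie under the central carbons of the diene, so the anhydride ends up cis to both aryl groups. The selectivity needed is endo over exo; the flat, compact, doubly activated dienophile and kinetic control well below the temperature of cycloreversion secure it. There is no face selectivity, since the two faces of 4 differ only through the remote methyl and benzyl ethers, so 6 forms as a racemate.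

Step 4
Reactants: 6 racemic all-cis anhydride
Product: 7 racemic all-cis [3-[4-(benzyloxy)phenyl]-6-(4-methoxyphenyl)cyclohex-4-ene-1,2-diyl]dimethanol
Conditions: LiAlH4, THF, 0 °C → rt
Reagents that add atoms: none
Why: Hydride reduction of a cyclic anhydride to the 1,4-diol; reduction of each carbonyl is faster than enolisation, so no stereocentre is touched.

Step 5
Reactants: 7 racemic diol
Product: 8 [(1S,2R,3R,6S)-3-[4-(benzyloxy)phenyl]-6-(4-methoxyphenyl)cyclohex-4-ene-1,2-diyl]dimethanol
Conditions: preparative SFC, amylose tris(3,5-dimethylphenylcarbamate) on silica, CO2/MeOH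
Reagents that add atoms: none
Why: Resolution by chromatography on a chiral stationary phase: the two hydroxyl groups give hydrogen-bond contacts to the carbamate selector, and the enantiomers differ by a methyl against a benzyl ether on otherwise mirror-related wings, a difference in size and π-surface that the selector should discriminate. No stereocentre is formed; the absolute configuration of all four centres is fixed by the choice of fraction, to be assigned by crystallography of a heavy-atom derivative.

Step 6
Reactants: 8 (1S,2R,3R,6S)-diol
Product: 9 (1S,2R,3R,6S)-3-[4-(benzyloxy)phenyl]-6-(4-methoxyphenyl)cyclohex-4-ene-1,2-dicarbaldehyde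
Conditions: (COCl)2, DMSO, CH2Cl2, −78 °C; Et3N, −78 → −20 °C; non-aqueous work-up, used crude
Reagents that add atoms: none
Why: Swern oxidation: both hydroxyl groups are converted into alkoxysulfonium ions before the base is added, so the dialdehyde forms instead of a lactol or lactone; the low temperature limits epimerisation α to the formyl groups.

Step 7
Reactants: 10 1,3,5-trifluorobenzene
Product: 11 1,3-bis(benzyloxy)-5-fluorobenzene
Conditions: BnOH (2.1 equiv), KOt-Bu, DMSO, rt → 80 °C
Reagents that add atoms: benzyl alcohol, OCc1ccccc1
Why: Twofold nucleophilic aromatic substitution: each fluorine is activated inductively by the two meta fluorines, and an entering alkoxy group sits meta to the remaining fluorines and does not shut them down by resonance; the third substitution is the slowest, so stoichiometry and temperature stop the reaction at the monofluoride.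

Step 8
Reactants: 11 1,3-bis(benzyloxy)-5-fluorobenzene
Product: 12 1,5-bis(benzyloxy)-2-bromo-3-fluorobenzene
Conditions: NBS, MeCN, 0 °C → rt
Reagents that add atoms: N-bromosuccinimide, O=C1CCC(=O)N1Br
Why: Electrophilic aromatic bromination: the position next to fluorine is ortho to one benzyloxy group and para to the other and is less hindered than the position flanked by two benzyloxy groups, as with other 5-substituted resorcinol diethers; the bromine fixes the later metalation site.

Step 9
Reactants: 9 (1S,2R,3R,6S)-dialdehyde; 12 1,5-bis(benzyloxy)-2-bromo-3-fluorobenzene (two molar equivalents enter the product, one per formyl group)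
Product: 14 bis-carbinol from twofold aryl addition to 9 (carbinol centres as mixtures), via aryl Grignard reagent 13 (not isolated)
Conditions: 12 (2.5 equiv), i-PrMgCl·LiCl (2.5 equiv), THF, 0 °C → rt; then 9 (1.0 equiv), −40 → 0 °C; pH 7 buffer
Reagents that add atoms: second equivalent of 12, 1,5-bis(benzyloxy)-2-bromo-3-fluorobenzene, Fc1cc(OCc2ccccc2)cc(OCc2ccccc2)c1Br
Why: Bromine–magnesium exchange, helped by the flanking fluorine and alkoxy group, gives an ortho-fluoroaryl Grignard reagent that tolerates 0 °C without aryne formation. Two equivalents of it add 1,2 to the two formyl groups of 9, one aryl group per aldehyde, so two equivalents of 12 are consumed; the excess and warming carry the second addition through any magnesium lactolate formed after the first. The new carbinol centres are erased in step 10.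

Step 10
Reactants: 14 bis-carbinol
Product: 15 [(1S,2R,3R,6S)-3-[4-(benzyloxy)phenyl]-6-(4-methoxyphenyl)cyclohex-4-ene-1,2-diyl]bis{[2,4-bis(benzyloxy)-6-fluorophenyl]methanone}
Conditions: Dess–Martin periodinane, NaHCO3 (buffer), CH2Cl2, 0 °C → rt
Reagents that add atoms: none
Why: Dess–Martin oxidation of two secondary benzylic alcohols under buffered, non-basic conditions, which avoids acid-promoted cyclodehydration of the electron-rich 1,4-diol and epimerisation α to the new ketones.

Step 11
Reactants: 15 all-cis diketone
Product: 17 (1R,2S,3R,4S)-2,3-bis[2,4-bis(benzyloxy)-6-fluorobenzoyl]-1-[4-(benzyloxy)phenyl]-4-(4-methoxyphenyl)butane-1,4-diyl diformate, via ring-opened dialdehyde 16 (not isolated)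
Conditions: O3, CH2Cl2, −78 °C (indicator dye end point); PPh3 (1.0 equiv), −78 °C → rt; then mCPBA, NaHCO3 (buffer), CH2Cl2, 0 °C
Reagents that add atoms: ozone, [O-][O+]=O; 3-chloroperoxybenzoic acid, OOC(=O)c1cccc(Cl)c1
Why: Ozonolysis with reductive work-up cleaves the only alkene, then Baeyer–Villiger oxidation of the α-branched aldehydes: in the peracid adduct the secondary 4-alkoxybenzylic carbon migrates in preference to hydride and with retention, so C-2 and C-2'' receive oxygen exactly where the alkene carbons stood. The twisted, hindered aryl ketones are much slower Baeyer–Villiger substrates than aldehydes, and the neutral, cold conditions keep 16 from enolising.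

Step 12
Reactants: 17 bis-formate
Product: 19 5,7,5'',7'',4'''-penta-O-benzyl ether of the target (2S,3R,2''R,3''S), via diol 18 (not isolated)
Conditions: K2CO3 (cat.), MeOH/THF, 0 °C; solvent exchange; then Cs2CO3, DMF, 0 °C → rt
Reagents that add atoms: none
Why: Methanolysis of the formates, then twofold intramolecular nucleophilic aromatic substitution: each benzylic alkoxide attacks the fluorine-bearing carbon ortho to its β-carbonyl through a six-membered transition state, with the ketone stabilising the Meisenheimer intermediate. The C-2–O and C-2''–O bonds are never broken, so configuration is retained, and C-3 and C-3'' already hold the thermodynamically preferred 2,3-trans arrangement, so any enolisation there is self-correcting.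

Step 13
Reactants: 19 penta-O-benzyl biflavanone
Product: 20 (2S,3R)-3-[(2R,3S)-5,7-dihydroxy-2-(4-hydroxyphenyl)-4-oxochroman-3-yl]-5,7-dihydroxy-2-(4-methoxyphenyl)chroman-4-one (CNP0196568.3)
Conditions: H2 (1 atm), Pd/C, EtOAc/MeOH, rt
Reagents that add atoms: none
Why: Hydrogenolysis of five benzyl ethers under neutral conditions; the methyl ether is inert, and the chelated aryl ketones and the cyclic benzylic C-2–O-1 ethers react far more slowly than O-benzyl groups at ambient pressure.

## Compound list

1 | 4-(benzyloxy)benzyl chloride | ClCc1ccc(OCc2ccccc2)cc1 | starting material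
2 | diethyl [4-(benzyloxy)benzyl]phosphonate | CCOP(=O)(Cc1ccc(OCc2ccccc2)cc1)OCC | intermediate
3 | (E)-4-methoxycinnamaldehyde | COc1ccc(/C=C/C=O)cc1 | starting material
4 | (1E,3E)-1-[4-(benzyloxy)phenyl]-4-(4-methoxyphenyl)buta-1,3-diene | COc1ccc(/C=C/C=C/c2ccc(OCc3ccccc3)cc2)cc1 | intermediate
5 | maleic anhydride | O=C1OC(=O)C=C1 | starting material
6 | rac-(3aR,4R,7S,7aS)-4-[4-(benzyloxy)phenyl]-7-(4-methoxyphenyl)-3a,4,7,7a-tetrahydro-2-benzofuran-1,3-dione (all-cis; racemate, the enantiomer carried on is drawn) | COc1ccc([C@H]2C=C[C@@H](c3ccc(OCc4ccccc4)cc3)[C@H]3C(=O)OC(=O)[C@@H]23)cc1 | intermediate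
7 | rac-[(1S,2R,3R,6S)-3-[4-(benzyloxy)phenyl]-6-(4-methoxyphenyl)cyclohex-4-ene-1,2-diyl]dimethanol (all-cis; racemate, the enantiomer carried on is drawn) | COc1ccc([C@H]2C=C[C@@H](c3ccc(OCc4ccccc4)cc3)[C@@H](CO)[C@H]2CO)cc1 | intermediate
8 | [(1S,2R,3R,6S)-3-[4-(benzyloxy)phenyl]-6-(4-methoxyphenyl)cyclohex-4-ene-1,2-diyl]dimethanol (single enantiomer) | COc1ccc([C@H]2C=C[C@@H](c3ccc(OCc4ccccc4)cc3)[C@@H](CO)[C@H]2CO)cc1 | intermediate
9 | (1S,2R,3R,6S)-3-[4-(benzyloxy)phenyl]-6-(4-methoxyphenyl)cyclohex-4-ene-1,2-dicarbaldehyde | COc1ccc([C@H]2C=C[C@@H](c3ccc(OCc4ccccc4)cc3)[C@@H](C=O)[C@H]2C=O)cc1 | intermediate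
10 | 1,3,5-trifluorobenzene | Fc1cc(F)cc(F)c1 | starting material
11 | 1,3-bis(benzyloxy)-5-fluorobenzene | Fc1cc(OCc2ccccc2)cc(OCc2ccccc2)c1 | intermediate
12 | 1,5-bis(benzyloxy)-2-bromo-3-fluorobenzene | Fc1cc(OCc2ccccc2)cc(OCc2ccccc2)c1Br | intermediate
13 | [2,4-bis(benzyloxy)-6-fluorophenyl]magnesium chloride (LiCl complex; not isolated) | Fc1cc(OCc2ccccc2)cc(OCc2ccccc2)c1[Mg]Cl | intermediate
14 | [(1S,2R,3R,6S)-3-[4-(benzyloxy)phenyl]-6-(4-methoxyphenyl)cyclohex-4-ene-1,2-diyl]bis{[2,4-bis(benzyloxy)-6-fluorophenyl]methanol} (carbinol centres as mixtures) | COc1ccc([C@H]2C=C[C@@H](c3ccc(OCc4ccccc4)cc3)[C@@H](C(O)c3c(F)cc(OCc4ccccc4)cc3OCc3ccccc3)[C@H]2C(O)c2c(F)cc(OCc3ccccc3)cc2OCc2ccccc2)cc1 | intermediate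
15 | [(1S,2R,3R,6S)-3-[4-(benzyloxy)phenyl]-6-(4-methoxyphenyl)cyclohex-4-ene-1,2-diyl]bis{[2,4-bis(benzyloxy)-6-fluorophenyl]methanone} | COc1ccc([C@H]2C=C[C@@H](c3ccc(OCc4ccccc4)cc3)[C@@H](C(=O)c3c(F)cc(OCc4ccccc4)cc3OCc3ccccc3)[C@H]2C(=O)c2c(F)cc(OCc3ccccc3)cc2OCc2ccccc2)cc1 | intermediate
16 | (2R,3R,4S,5S)-3,4-bis[2,4-bis(benzyloxy)-6-fluorobenzoyl]-2-[4-(benzyloxy)phenyl]-5-(4-methoxyphenyl)hexanedial (not isolated) | COc1ccc([C@@H](C=O)[C@H](C(=O)c2c(F)cc(OCc3ccccc3)cc2OCc2ccccc2)[C@H](C(=O)c2c(F)cc(OCc3ccccc3)cc2OCc2ccccc2)[C@@H](C=O)c2ccc(OCc3ccccc3)cc2)cc1 | intermediate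
17 | (1R,2S,3R,4S)-2,3-bis[2,4-bis(benzyloxy)-6-fluorobenzoyl]-1-[4-(benzyloxy)phenyl]-4-(4-methoxyphenyl)butane-1,4-diyl diformate | COc1ccc([C@@H](OC=O)[C@H](C(=O)c2c(F)cc(OCc3ccccc3)cc2OCc2ccccc2)[C@H](C(=O)c2c(F)cc(OCc3ccccc3)cc2OCc2ccccc2)[C@@H](OC=O)c2ccc(OCc3ccccc3)cc2)cc1 | intermediate
18 | (1R,2S,3R,4S)-2,3-bis[2,4-bis(benzyloxy)-6-fluorobenzoyl]-1-[4-(benzyloxy)phenyl]-4-(4-methoxyphenyl)butane-1,4-diol (not isolated) | COc1ccc([C@@H](O)[C@H](C(=O)c2c(F)cc(OCc3ccccc3)cc2OCc2ccccc2)[C@H](C(=O)c2c(F)cc(OCc3ccccc3)cc2OCc2ccccc2)[C@@H](O)c2ccc(OCc3ccccc3)cc2)cc1 | intermediate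
19 | (2S,3R)-5,7-bis(benzyloxy)-3-[(2R,3S)-5,7-bis(benzyloxy)-2-[4-(benzyloxy)phenyl]-4-oxochroman-3-yl]-2-(4-methoxyphenyl)chroman-4-one | COc1ccc([C@H]2Oc3cc(OCc4ccccc4)cc(OCc4ccccc4)c3C(=O)[C@@H]2[C@@H]2C(=O)c3c(OCc4ccccc4)cc(OCc4ccccc4)cc3O[C@H]2c2ccc(OCc3ccccc3)cc2)cc1 | intermediate
20 | (2S,3R)-3-[(2R,3S)-5,7-dihydroxy-2-(4-hydroxyphenyl)-4-oxochroman-3-yl]-5,7-dihydroxy-2-(4-methoxyphenyl)chroman-4-one (CNP0196568.3) | COc1ccc([C@H]2Oc3cc(O)cc(O)c3C(=O)[C@@H]2[C@@H]2C(=O)c3c(O)cc(O)cc3O[C@H]2c2ccc(O)cc2)cc1 | target

## Step count and least certain steps

Total step count: 13. Longest linear sequence: 11 steps (steps 1 to 6 and 9 to 13); the fluoroarene branch (steps 7 and 8) joins at step 9.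

Step 3 (key step). The reaction type is well precedented. The most likely fault is incomplete conversion of the sparingly soluble diene together with some loss of endo selectivity on prolonged heating, because both termini of 4 carry aryl groups and the s-cis conformer is little populated. Fallback: starting from 4, the cycloaddition is run in neat diethyl maleate as dienophile and solvent, which also adds suprafacially and endo, to give racemic all-cis diethyl 3-[4-(benzyloxy)phenyl]-6-(4-methoxyphenyl)cyclohex-4-ene-1,2-dicarboxylate F1; reduction of F1 with LiAlH4 returns to the route at 7.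

Step 5. The most likely fault is insufficient chiral recognition, because the enantiomers differ only in which of two mirror-related aryl wings carries benzyl instead of methyl. Fallback: starting from 7, both hydroxyl groups are esterified with (1S)-camphanic chloride (pyridine, DMAP). This gives two diastereomers, the bis[(1S,4R)-camphanate] of 8, F2, and the bis[(1S,4R)-camphanate] of the enantiomer of 8, F3. They are separated by fractional crystallisation, and methanolysis of F2 (K2CO3, MeOH) returns to the route at 8.

Step 6 (with its sequel in steps 9 and 10). The most likely fault is epimerisation α to the formyl groups under the amine base, since the all-cis dialdehyde relieves strain by going trans, together with hydration or lactol formation of the 1,4-dialdehyde. In the sequel the mono-adduct may be held back as a lactolate, so that the second aryl group is not taken up, and the electron-rich carbinols of 14 may cyclodehydrate. Fallback: starting from 6, Fischer esterification (MeOH, H2SO4) gives the all-cis dimethyl 3-[4-(benzyloxy)phenyl]-6-(4-methoxyphenyl)cyclohex-4-ene-1,2-dicarboxylate F4, which is resolved on the same chiral stationary phase. Acylation of an excess of 13 by F4 (one aryl group per ester) stops at the ketone, because a 2,6-disubstituted aryl ketone does not accept a second hindered aryl group. This returns to the route at 15 and bypasses 7, 8, 9 and 14.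

Step 11. The most likely faults are attack of ozone on the benzyloxyarene rings in competition with the hindered alkene, and enolisation of the α-aryl aldehyde groups of 16 (loss of configuration at C-2 and C-2'') before oxygen insertion. Fallback: starting from 15, dihydroxylation with OsO4 (cat.)/NMO, which leaves arenes alone and attacks the face opposite to the aryl groups, gives the 4,5-cis-diol of 15, F5. Cleavage with Pb(OAc)4 in CH2Cl2 at −20 °C gives 16 under neutral, anhydrous conditions, and mCPBA is added directly, returning to the route at 17.

Step 12. The most likely fault is retro-aldol cleavage (and E1cB dehydration) of the β-hydroxy ketone alkoxides of 18, competing with ring closure on a fluoroarene that two alkoxy groups make less electrophilic. Fallback: starting from 17, both ketones are reduced first (NaBH4, MeOH/THF, then K2CO3) to the tetraol F6, in which no retro-aldol path exists. Intramolecular substitution of the unactivated aryl fluorides by the benzylic alkoxides (KOt-Bu, DMSO, 80–100 °C, six-membered closure) gives the bis(chroman-4-ol) F7, and oxidation of both benzylic alcohols with Dess–Martin periodinane returns to the route at 19.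

## Further compounds

F1 | step 3 | diethyl rac-(1S,2R,3R,6S)-3-[4-(benzyloxy)phenyl]-6-(4-methoxyphenyl)cyclohex-4-ene-1,2-dicarboxylate (all-cis, racemate) | COc1ccc([C@H]2C=C[C@@H](c3ccc(OCc4ccccc4)cc3)[C@@H](C(=O)OCC)[C@H]2C(=O)OCC)cc1
F2 | step 5 | bis[(1S,4R)-camphanate] of 8 | COc1ccc([C@H]2C=C[C@@H](c3ccc(OCc4ccccc4)cc3)[C@@H](COC(=O)[C@@]34CC[C@@](C)(C(=O)O3)C4(C)C)[C@H]2COC(=O)[C@@]23CC[C@@](C)(C(=O)O2)C3(C)C)cc1
F3 | step 5 | bis[(1S,4R)-camphanate] of the enantiomer of 8 | COc1ccc([C@@H]2C=C[C@H](c3ccc(OCc4ccccc4)cc3)[C@H](COC(=O)[C@@]34CC[C@@](C)(C(=O)O3)C4(C)C)[C@@H]2COC(=O)[C@@]23CC[C@@](C)(C(=O)O2)C3(C)C)cc1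
F4 | step 6 | dimethyl (1S,2R,3R,6S)-3-[4-(benzyloxy)phenyl]-6-(4-methoxyphenyl)cyclohex-4-ene-1,2-dicarboxylate (made racemic, then resolved) | COc1ccc([C@H]2C=C[C@@H](c3ccc(OCc4ccccc4)cc3)[C@@H](C(=O)OC)[C@H]2C(=O)OC)cc1
F5 | step 11 | 4,5-cis-diol of 15 (the four original ring hydrogens all cis; both hydroxyl groups on the face opposite to the two aryl and two aroyl groups) | COc1ccc([C@H]2[C@H](O)[C@H](O)[C@@H](c3ccc(OCc4ccccc4)cc3)[C@@H](C(=O)c3c(F)cc(OCc4ccccc4)cc3OCc3ccccc3)[C@H]2C(=O)c2c(F)cc(OCc3ccccc3)cc2OCc2ccccc2)cc1
F6 | step 12 | tetraol from reduction of both ketones of 18 (C-4 and C-4'' carbinols as mixtures) | COc1ccc([C@@H](O)[C@H](C(O)c2c(F)cc(OCc3ccccc3)cc2OCc2ccccc2)[C@H](C(O)c2c(F)cc(OCc3ccccc3)cc2OCc2ccccc2)[C@@H](O)c2ccc(OCc3ccccc3)cc2)cc1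
F7 | step 12 | bis(chroman-4-ol) corresponding to 19 (C-4 and C-4'' carbinols as mixtures) | COc1ccc([C@H]2Oc3cc(OCc4ccccc4)cc(OCc4ccccc4)c3C(O)[C@@H]2[C@@H]2C(O)c3c(OCc4ccccc4)cc(OCc4ccccc4)cc3O[C@H]2c2ccc(OCc3ccccc3)cc2)cc1
A1 | alternative 1 | 4'''-O-benzyl ether of 20 | COc1ccc([C@H]2Oc3cc(O)cc(O)c3C(=O)[C@@H]2[C@@H]2C(=O)c3c(O)cc(O)cc3O[C@H]2c2ccc(OCc3ccccc3)cc2)cc1
A2 | alternative 1 | (2S,3R)-5-bromo-3-[(2R,3S)-5-bromo-2-[4-(benzyloxy)phenyl]-4-oxo-3,4-dihydro-2H-pyran-3-yl]-2-(4-methoxyphenyl)-2,3-dihydro-4H-pyran-4-one | COc1ccc([C@H]2OC=C(Br)C(=O)[C@@H]2[C@@H]2C(=O)C(Br)=CO[C@H]2c2ccc(OCc3ccccc3)cc2)cc1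
A3 | alternative 1 | 1-methoxy-1,3-bis(trimethylsilyloxy)buta-1,3-diene | COC(O[Si](C)(C)C)=CC(=C)O[Si](C)(C)C
A4 | alternative 2 | 5,5''-di-O-(tert-butyldimethylsilyl)-7,7'',4'''-tri-O-benzyl ether of 20 | COc1ccc([C@H]2Oc3cc(OCc4ccccc4)cc(O[Si](C)(C)C(C)(C)C)c3C(=O)[C@@H]2[C@@H]2C(=O)c3c(O[Si](C)(C)C(C)(C)C)cc(OCc4ccccc4)cc3O[C@H]2c2ccc(OCc3ccccc3)cc2)cc1
A5 | alternative 2 | (2R,3S)-7-(benzyloxy)-2-[4-(benzyloxy)phenyl]-5-(tert-butyldimethylsilyloxy)-3-{2-[4-(benzyloxy)-2-(tert-butyldimethylsilyloxy)-6-(4-methoxybenzyloxy)phenyl]-1-diazo-2-oxoethyl}chroman-4-one | COc1ccc(COc2cc(OCc3ccccc3)cc(O[Si](C)(C)C(C)(C)C)c2C(=O)C(=[N+]=[N-])[C@@H]2C(=O)c3c(O[Si](C)(C)C(C)(C)C)cc(OCc4ccccc4)cc3O[C@H]2c2ccc(OCc3ccccc3)cc2)cc1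
A6 | alternative 3 | pentacyclic furan-bridged bis-chromene (penta-O-benzyl, 4'-O-methyl) | COc1ccc([C@H]2Oc3cc(OCc4ccccc4)cc(OCc4ccccc4)c3-c3oc4-c5c(OCc6ccccc6)cc(OCc6ccccc6)cc5O[C@@H](c5ccc(OCc6ccccc6)cc5)c4c32)cc1
A7 | alternative 3 | furo-fused chromene of unit A carrying a 2-hydroxy-4,6-bis(benzyloxy)phenyl group on the free furan α-carbon | COc1ccc([C@H]2Oc3cc(OCc4ccccc4)cc(OCc4ccccc4)c3-c3oc(-c4c(O)cc(OCc5ccccc5)cc4OCc4ccccc4)cc32)cc1
A8 | alternative 3 | 4-(benzyloxy)benzaldehyde | O=Cc1ccc(OCc2ccccc2)cc1
A9 | alternative 3 | Z-ene-dione from oxidative opening of the furan of A6 (C-3=C-3'' double bond between the two penta-O-benzyl chroman-4-one units, carbonyl groups cis) | COc1ccc([C@H]2Oc3cc(OCc4ccccc4)cc(OCc4ccccc4)c3C(=O)/C2=C2\C(=O)c3c(OCc4ccccc4)cc(OCc4ccccc4)cc3O[C@H]2c2ccc(OCc3ccccc3)cc2)cc1
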